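**Retrosynthetic overview**

- The target 20 comes from its 3,7-di-O-benzyl ether 19 by hydrogenolysis.
- The strategy rests on ring C of the flavone half (O1, C2, C3, C4, C4a). It lies between a ring A that is mirror-symmetric about the C4a···C7–OMe axis and the central anisole ring. Cutting C4a–C4, C4–C3 and O1–C2 gives 2-iodo-5-methoxyresorcinol 15 (C4a and both oxygens), carbon monoxide 16 (C4) and aryl alkyne 10 (C2, C3).
- Alkyne 10 comes from aldehyde 9 by one-carbon homologation. Aldehyde 9 comes from a Suzuki biaryl bond between C6 of bromoflavonol 7 and boronic acid 8.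
- Bromoflavonol 7 comes from acetophenone 3 and 4-methoxybenzaldehyde 4 by chalcone formation and oxidative cyclization. Iodide 15 comes from 5-methoxyresorcinol 11 by acetal-directed lithiation and iodination.
- Ring order: the flavonol pyranone is closed first (step 3), and flavone ring C last (step 10).

Key step: step 10

**Route**

Step 1
Reactants: 1 2,4-dihydroxyacetophenone
Product: 2 1-(5-bromo-2,4-dihydroxyphenyl)ethanone
Conditions: NBS (1.0 equiv), MeCN, 0 °C to rt
Reagents that add atoms: N-bromosuccinimide, O=C1CCC(=O)N1Br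
Why: Electrophilic aromatic bromination; C5 is para to the chelated 2-OH and ortho to the 4-OH and is unhindered, whereas C3 is crowded between two oxygens, so one equivalent of NBS should give the 5-bromide.

Step 2
Reactants: 2 1-(5-bromo-2,4-dihydroxyphenyl)ethanone
Product: 3 1-[4-(benzyloxy)-5-bromo-2-hydroxyphenyl]ethanone
Conditions: BnBr (1.05 equiv), K2CO3, acetone, reflux
Reagents that add atoms: benzyl bromide, BrCc1ccccc1
Why: Williamson etherification; the 2-OH is tied up in a hydrogen bond to the acetyl carbonyl and is the less acidic phenol, so a slight excess of benzyl bromide should alkylate only the 4-OH.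

Step 3
Reactants: 3 1-[4-(benzyloxy)-5-bromo-2-hydroxyphenyl]ethanone; 4 4-methoxybenzaldehyde
Product: 6 7-(benzyloxy)-6-bromo-3-hydroxy-2-(4-methoxyphenyl)-4H-chromen-4-one, via 2'-hydroxychalcone 5 (not isolated)
Conditions: KOH, EtOH, rt; then 30% H2O2, 0 °C to rt; then aq. HCl
Reagents that add atoms: hydrogen peroxide, OO
Why: Claisen–Schmidt aldol condensation to the E-chalcone followed in the same pot by Algar–Flynn–Oyamada oxidative cyclization; with no substituent at C6' of the chalcone, six-membered closure to the flavonol is expected rather than aurone formation, and the aryl bromide and benzyl ether are inert to alkaline peroxide.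

Step 4
Reactants: 6 7-(benzyloxy)-6-bromo-3-hydroxy-2-(4-methoxyphenyl)-4H-chromen-4-one
Product: 7 3,7-bis(benzyloxy)-6-bromo-2-(4-methoxyphenyl)-4H-chromen-4-one
Conditions: BnBr (1.3 equiv), K2CO3, DMF, 60 °C
Reagents that add atoms: benzyl bromide, BrCc1ccccc1
Why: Williamson etherification of the acidic enolic 3-OH, the only free hydroxyl left, which also removes the acidic proton before the palladium and base-mediated steps.

Step 5
Reactants: 7 3,7-bis(benzyloxy)-6-bromo-2-(4-methoxyphenyl)-4H-chromen-4-one; 8 5-formyl-2-methoxyphenylboronic acid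
Product: 9 3-[3,7-bis(benzyloxy)-2-(4-methoxyphenyl)-4-oxo-4H-chromen-6-yl]-4-methoxybenzaldehyde
Conditions: Pd(OAc)2 (3 mol %), SPhos (6 mol %), K3PO4, toluene/H2O, 90 °C
Reagents that add atoms: none
Why: Suzuki–Miyaura coupling; the electron-rich biaryl phosphine should speed oxidative addition into the ortho-alkoxy aryl bromide and outpace protodeboronation of the ortho-methoxy boronic acid, and the aldehyde is tolerated.

Step 6
Reactants: 9 3-[3,7-bis(benzyloxy)-2-(4-methoxyphenyl)-4-oxo-4H-chromen-6-yl]-4-methoxybenzaldehyde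
Product: 10 3,7-bis(benzyloxy)-6-(5-ethynyl-2-methoxyphenyl)-2-(4-methoxyphenyl)-4H-chromen-4-one
Conditions: dimethyl (1-diazo-2-oxopropyl)phosphonate (1.5 equiv), K2CO3, MeOH/THF, 0 °C to rt
Reagents that add atoms: dimethyl (1-diazo-2-oxopropyl)phosphonate, CC(=O)C(=[N+]=[N-])P(=O)(OC)OC
Why: Ohira–Bestmann (Seyferth–Gilbert) homologation; methanolysis releases the diazomethylphosphonate anion, which olefinates the aryl aldehyde, and the diazoalkene loses N2 with a 1,2-hydride shift to give the terminal alkyne, while carbonate at room temperature should leave the 3-alkoxyflavone ring closed.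

Step 7
Reactants: 11 5-methoxyresorcinol
Product: 12 1-methoxy-3,5-bis(methoxymethoxy)benzene
Conditions: MOMCl (2.5 equiv), i-Pr2NEt, CH2Cl2, 0 °C to rt
Reagents that add atoms: chloromethyl methyl ether, COCCl
Why: O-alkylation of both phenols with the reactive alpha-chloro ether under amine base installs two acetal groups that direct the lithiation of the next step.

Step 8
Reactants: 12 1-methoxy-3,5-bis(methoxymethoxy)benzene
Product: 14 2-iodo-5-methoxy-1,3-bis(methoxymethoxy)benzene, via aryllithium 13 (not isolated)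
Conditions: n-BuLi (1.1 equiv), THF, 0 °C; then I2, THF, −78 °C to rt; aq. Na2S2O3
Reagents that add atoms: iodine, II
Why: Directed ortho-metalation; C2 lies between two chelating methoxymethoxy groups and should be deprotonated in preference to C4 and C6, which have one such neighbour and a weaker methoxy director, and iodine traps the aryllithium at that carbon.

Step 9
Reactants: 14 2-iodo-5-methoxy-1,3-bis(methoxymethoxy)benzene
Product: 15 2-iodo-5-methoxybenzene-1,3-diol
Conditions: HCl (cat.), MeOH, rt to 40 °C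
Reagents that add atoms: none
Why: Acid-catalysed acetal exchange with methanol releases both phenols, and dilute acid near room temperature is chosen to avoid ipso-protonation and loss of iodine from the electron-rich ring.

Step 10
Reactants: 15 2-iodo-5-methoxybenzene-1,3-diol; 16 carbon monoxide; 10 3,7-bis(benzyloxy)-6-(5-ethynyl-2-methoxyphenyl)-2-(4-methoxyphenyl)-4H-chromen-4-one
Product: 19 3,7-di-O-benzyl derivative of the target, via aryl ynone 17 (not isolated), via enaminone 18 (not isolated)
Conditions: PdCl2(PPh3)2 (5 mol %), CO (20 bar), Et2NH/DMF, 120 °C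
Reagents that add atoms: none
Why: Zerovalent palladium, formed from PdCl2(PPh3)2 under CO and amine, inserts into the C–I bond of 15, CO insertion gives the aroylpalladium iodide (C4a–C4), and copper-free coupling with the terminal alkyne of 10 gives ynone 17 (C4–C3). This is the known carbonylative Sonogashira annulation of 2-iodophenols with terminal alkynes to flavones. Diethylamine then adds to the ynone to give enaminone 18, and a phenol oxygen attacks the amine-bearing carbon in a 6-endo addition–elimination that expels diethylamine and closes ring C (O1–C2), so the amine leaves no atoms in 19. No stereocenter is formed. The step needs 6-endo closure rather than 5-exo closure to an aurone, which the enaminone pathway secures because its electrophilic carbon is the future C2; there is no choice between the two phenol oxygens because they are mirror-related, and the unused one becomes the hydrogen-bonded C5–OH. CO pressure should favour carbonylative coupling over direct alkynylation and, together with the fast reaction of the aroylpalladium with the acetylide, over amide formation, while the benzyl ethers, methyl ethers and the existing flavonol pyranone should be inert.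

Step 11
Reactants: 19 3,7-di-O-benzyl derivative of the target
Product: 20 target
Conditions: H2 (1 atm), Pd/C (10%), THF/MeOH, rt
Reagents that add atoms: none
Why: Catalytic hydrogenolysis cleaves both benzylic C–O bonds at atmospheric pressure, while the conjugated C2–C3 double bonds of the two chromenones and the three methyl ethers should remain untouched.

**Compound list**

1 | 2,4-dihydroxyacetophenone | CC(=O)c1ccc(O)cc1O | starting material
2 | 1-(5-bromo-2,4-dihydroxyphenyl)ethanone | CC(=O)c1cc(Br)c(O)cc1O | intermediate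
3 | 1-[4-(benzyloxy)-5-bromo-2-hydroxyphenyl]ethanone | CC(=O)c1cc(Br)c(OCc2ccccc2)cc1O | intermediate
4 | 4-methoxybenzaldehyde | COc1ccc(C=O)cc1 | starting material
5 | (E)-1-[4-(benzyloxy)-5-bromo-2-hydroxyphenyl]-3-(4-methoxyphenyl)prop-2-en-1-one (2'-hydroxychalcone, not isolated) | COc1ccc(/C=C/C(=O)c2cc(Br)c(OCc3ccccc3)cc2O)cc1 | intermediate
6 | 7-(benzyloxy)-6-bromo-3-hydroxy-2-(4-methoxyphenyl)-4H-chromen-4-one | COc1ccc(-c2oc3cc(OCc4ccccc4)c(Br)cc3c(=O)c2O)cc1 | intermediate
7 | 3,7-bis(benzyloxy)-6-bromo-2-(4-methoxyphenyl)-4H-chromen-4-one | COc1ccc(-c2oc3cc(OCc4ccccc4)c(Br)cc3c(=O)c2OCc2ccccc2)cc1 | intermediate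
8 | 5-formyl-2-methoxyphenylboronic acid | COc1ccc(C=O)cc1B(O)O | starting material
9 | 3-[3,7-bis(benzyloxy)-2-(4-methoxyphenyl)-4-oxo-4H-chromen-6-yl]-4-methoxybenzaldehyde | COc1ccc(-c2oc3cc(OCc4ccccc4)c(-c4cc(C=O)ccc4OC)cc3c(=O)c2OCc2ccccc2)cc1 | intermediate
10 | 3,7-bis(benzyloxy)-6-(5-ethynyl-2-methoxyphenyl)-2-(4-methoxyphenyl)-4H-chromen-4-one | COc1ccc(-c2oc3cc(OCc4ccccc4)c(-c4cc(C#C)ccc4OC)cc3c(=O)c2OCc2ccccc2)cc1 | intermediate
11 | 5-methoxyresorcinol | COc1cc(O)cc(O)c1 | starting material
12 | 1-methoxy-3,5-bis(methoxymethoxy)benzene | COCOc1cc(OC)cc(OCOC)c1 | intermediate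
13 | [4-methoxy-2,6-bis(methoxymethoxy)phenyl]lithium (aryllithium, not isolated) | [Li]c1c(OCOC)cc(OC)cc1OCOC | intermediate
14 | 2-iodo-5-methoxy-1,3-bis(methoxymethoxy)benzene | COCOc1cc(OC)cc(OCOC)c1I | intermediate
15 | 2-iodo-5-methoxybenzene-1,3-diol | COc1cc(O)c(I)c(O)c1 | intermediate
16 | carbon monoxide | [C-]#[O+] | starting material
17 | 3-{3-[3,7-bis(benzyloxy)-2-(4-methoxyphenyl)-4-oxo-4H-chromen-6-yl]-4-methoxyphenyl}-1-(2,6-dihydroxy-4-methoxyphenyl)prop-2-yn-1-one (aryl ynone, not isolated) | COc1cc(O)c(C(=O)C#Cc2ccc(OC)c(-c3cc4c(=O)c(OCc5ccccc5)c(-c5ccc(OC)cc5)oc4cc3OCc3ccccc3)c2)c(O)c1 | intermediate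
18 | (E)-3-{3-[3,7-bis(benzyloxy)-2-(4-methoxyphenyl)-4-oxo-4H-chromen-6-yl]-4-methoxyphenyl}-3-(diethylamino)-1-(2,6-dihydroxy-4-methoxyphenyl)prop-2-en-1-one (enaminone, not isolated; drawn as E, either geometry cyclizes) | COc1cc(O)c(C(=O)/C=C(/N(CC)CC)c2ccc(OC)c(-c3cc4c(=O)c(OCc5ccccc5)c(-c5ccc(OC)cc5)oc4cc3OCc3ccccc3)c2)c(O)c1 | intermediate
19 | 3,7-bis(benzyloxy)-6-[5-(5-hydroxy-7-methoxy-4-oxo-4H-chromen-2-yl)-2-methoxyphenyl]-2-(4-methoxyphenyl)-4H-chromen-4-one | COc1ccc(-c2oc3cc(OCc4ccccc4)c(-c4cc(-c5cc(=O)c6c(O)cc(OC)cc6o5)ccc4OC)cc3c(=O)c2OCc2ccccc2)cc1 | intermediate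
20 | target | COc1ccc(-c2oc3cc(O)c(-c4cc(-c5cc(=O)c6c(O)cc(OC)cc6o5)ccc4OC)cc3c(=O)c2O)cc1 | target

**Step count**

Total steps: 11. Longest linear sequence: 8 steps (steps 1 to 6, then 10 and 11); steps 7 to 9 form the three-step side branch to iodide 15.

**Steps most likely to fail**

1. Step 10. The aroylpalladium intermediate may be intercepted by diethylamine to give an amide. Direct alkynylation without CO uptake, followed by benzofuran closure, may also compete, and the electron-rich, doubly ortho-substituted aryl iodide may lose iodine reductively. Fallback: a Baker–Venkataraman construction of the same ring C, which sets out from aldehyde 9 and comes back at 19.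
   - Pinnick oxidation (NaClO2, NaH2PO4, 2-methyl-2-butene, t-BuOH/THF/H2O) should give 3-[3,7-bis(benzyloxy)-2-(4-methoxyphenyl)-4-oxo-4H-chromen-6-yl]-4-methoxybenzoic acid F1.
   - Esterification (EDC·HCl, DMAP, CH2Cl2) with one of the two equivalent hydroxyls of purchased 1-(2,6-dihydroxy-4-methoxyphenyl)ethanone F2, used in excess, should give 2-acetyl-3-hydroxy-5-methoxyphenyl 3-[3,7-bis(benzyloxy)-2-(4-methoxyphenyl)-4-oxo-4H-chromen-6-yl]-4-methoxybenzoate F3.
   - Base-induced acyl transfer (KOH, pyridine, 50 °C) should give 1-{3-[3,7-bis(benzyloxy)-2-(4-methoxyphenyl)-4-oxo-4H-chromen-6-yl]-4-methoxyphenyl}-3-(2,6-dihydroxy-4-methoxyphenyl)propane-1,3-dione F4.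
   - Cyclodehydration (AcOH, cat. H2SO4, 90 °C) should then give 19, again with no choice between the two equivalent phenols.

2. Step 9. Acid may cause ipso-protonation of the very electron-rich ring, leading to loss or migration of iodine during acetal cleavage. Fallback: a fluoride-labile protecting group in place of the acid-labile one, which sets out from 11 and comes back at 15.
   - Alkylation with 2-(trimethylsilyl)ethoxymethyl chloride (i-Pr2NEt, CH2Cl2) should give 1-methoxy-3,5-bis{[2-(trimethylsilyl)ethoxy]methoxy}benzene F5.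
   - Lithiation (n-BuLi, THF, 0 °C) should give (4-methoxy-2,6-bis{[2-(trimethylsilyl)ethoxy]methoxy}phenyl)lithium F6, which is not isolated.
   - Quenching with I2 should give 2-iodo-5-methoxy-1,3-bis{[2-(trimethylsilyl)ethoxy]methoxy}benzene F7.
   - Fluoride-induced fragmentation (Bu4NF, THF, 60 °C) should release 15 under non-acidic conditions.

3. Step 11. Debenzylation may stall because the biflavonoid is poorly soluble, or the C2–C3 double bonds of the chromenones may be partly saturated on prolonged exposure to hydrogen. Fallback: non-reductive Lewis-acid dealkylation, which sets out from 19 and comes back at 20 with no new intermediate. BCl3 with pentamethylbenzene as benzyl-cation scavenger (CH2Cl2, −78 °C) should cleave both benzyl ethers, while the three methyl ethers, none of which is flanked by a carbonyl, should survive at that temperature.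

**Further compounds**

F1 | step 10 | 3-[3,7-bis(benzyloxy)-2-(4-methoxyphenyl)-4-oxo-4H-chromen-6-yl]-4-methoxybenzoic acid | COc1ccc(-c2oc3cc(OCc4ccccc4)c(-c4cc(C(=O)O)ccc4OC)cc3c(=O)c2OCc2ccccc2)cc1
F2 | step 10 | 1-(2,6-dihydroxy-4-methoxyphenyl)ethanone | CC(=O)c1c(O)cc(OC)cc1O
F3 | step 10 | 2-acetyl-3-hydroxy-5-methoxyphenyl 3-[3,7-bis(benzyloxy)-2-(4-methoxyphenyl)-4-oxo-4H-chromen-6-yl]-4-methoxybenzoate | CC(=O)c1c(O)cc(OC)cc1OC(=O)c1ccc(OC)c(-c2cc3c(=O)c(OCc4ccccc4)c(-c4ccc(OC)cc4)oc3cc2OCc2ccccc2)c1
F4 | step 10 | 1-{3-[3,7-bis(benzyloxy)-2-(4-methoxyphenyl)-4-oxo-4H-chromen-6-yl]-4-methoxyphenyl}-3-(2,6-dihydroxy-4-methoxyphenyl)propane-1,3-dione | COc1cc(O)c(C(=O)CC(=O)c2ccc(OC)c(-c3cc4c(=O)c(OCc5ccccc5)c(-c5ccc(OC)cc5)oc4cc3OCc3ccccc3)c2)c(O)c1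
F5 | step 9 | 1-methoxy-3,5-bis{[2-(trimethylsilyl)ethoxy]methoxy}benzene | COc1cc(OCOCC[Si](C)(C)C)cc(OCOCC[Si](C)(C)C)c1
F6 | step 9 | (4-methoxy-2,6-bis{[2-(trimethylsilyl)ethoxy]methoxy}phenyl)lithium | [Li]c1c(OCOCC[Si](C)(C)C)cc(OC)cc1OCOCC[Si](C)(C)C
F7 | step 9 | 2-iodo-5-methoxy-1,3-bis{[2-(trimethylsilyl)ethoxy]methoxy}benzene | COc1cc(OCOCC[Si](C)(C)C)c(I)c(OCOCC[Si](C)(C)C)c1
F0 | step 11 | none | none
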